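## Analysis of the target

2-O-Acetylzeylenone is a single carbocycle, a cyclohex-2-enone. It is numbered here C1 (quaternary carbinol carbon carrying the C7H2OBz arm), C2 (CHOAc), C3 (CHOBz), C4=C5 (alkene) and C6 (ketone). The three stereocentres C1 (S), C2 (S) and C3 (R) are contiguous: the free C1 hydroxyl is cis to the C2 acetate, and the C2 acetate is trans to the C3 benzoate. Four neighbouring carbons carry four different oxygen functions: a primary benzoate, a free tertiary alcohol, a secondary acetate and an allylic secondary benzoate. The compound is sensitive to base and strong acid, because the γ-acyloxy enone can eliminate and aromatise, esters can migrate between neighbouring oxygens, and the β-oxygenated ketone can open by retro-aldol cleavage. The hard points are the oxygenated quaternary centre C1 next to the ketone, its configuration relative to C2, and the late placing of three acyl groups of two kinds with one hydroxyl left free. The plan rests on the α-ketol formed by C1 (carbinol) and C6 (ketone). Its isomer, in which C6 is the carbinol carbon of a cyclopent-2-enol and C1 an exocyclic acyl carbon, is linked to it by a 1,2-shift of C2 that enlarges the five-membered ring to the six-membered enone. The remaining trans-diol C2/C3 has the configuration of C-2 and C-3 of D-arabinose.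

## Retrosynthetic reasoning

**21 ⇒ 19 + 20.** The C2–O acetyl bond is cut first. In zeylenone 19 the C2 hydroxyl is the only one that can still be acylated under mild conditions, since the C1 hydroxyl is tertiary. The forward step therefore needs no protecting group, only mildness.

**19 ⇒ 17 + 18.** The two benzoyl–oxygen bonds at C7 and C3 are cut, which leads to tetraol 17 and benzoyl chloride 18. This saves all protecting-group differentiation between the four oxygens. The forward reaction must distinguish the primary C7 and the allylic C3 hydroxyls from the C2 hydroxyl, which is wedged between the quaternary C1 and C3.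

**17 ⇒ 16.** The three O–H bonds at C7, C2 and C3 are taken back to one kind of silyl ether. One fluoride step then frees all of them, and silyl ethers are poor ligands for aluminium and survive a Lewis acid, which the next disconnection needs.

**16 ⇒ 15 (key disconnection).** The C1–C2 bond of 16 is cut and C2 is joined to C6. C6 becomes a carbinol carbon in a cyclopentene and C1 the carbonyl carbon of an exocyclic acyl group. This is the only cut that removes the six-membered ring and the oxygenated quaternary centre together. The gain is that the C1 configuration is no longer built on its own but follows from the C6 configuration in 15, which can be set by addition to a ketone. In the forward direction C2, not the vinylic C5, must migrate, with retention, through a chelated geometry.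

**15 ⇒ 14 ⇒ 12.** The C7–O silyl bond is cut to give diol 14. Its hydroxyacetyl group is then traced back to the 1-ethoxyvinyl group of 12, removing the C7–O bond and the C1 carbonyl oxygen. The enol ether is the most electron-rich π-bond of 12, so the forward oxidation can leave the ring alkene alone.

**12 ⇒ 9 + 11 (from 10).** The C6–C1 bond is cut, which gives enone 9 and the lithiated enol ether 11 made from ethyl vinyl ether 10. The C7 oxygen is deliberately not carried in the nucleophile. A sulfur-stabilised acyl anion with a silyloxy group on the neighbouring carbon would be set up for β-elimination, whereas 11 has no leaving group. The forward step must be a 1,2-addition from the face opposite to the C2 silyloxy group.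

**9 ⇒ 8 ⇒ 7.** The ketone is taken back to the allylic alcohol 8, and the ring alkene C4=C5 is cut to the two terminal alkenes of dienol 7. Ring-closing metathesis forms cyclopentenes readily and tolerates every group present.

**7 ⇒ 5 + 6.** The C5–C6 bond is cut to aldehyde 5 and vinylmagnesium bromide 6. The carbinol configuration formed here is irrelevant because the carbon becomes the ketone of 9.

**5 ⇒ 4 ⇒ 3 ⇒ 2 ⇒ 1.** The alkene and the aldehyde of 5 arise together from the 5-iodo furanoside 4 by reductive fragmentation. Compound 4 comes from D-arabinose 1 by glycosidation (2), iodination of the primary hydroxyl (3) and silylation. The sugar carbons C-2 and C-3 become C2 and C3 of the target without any bond to them being touched, so only C1 remains to be set.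

## Alternatives that were turned down

**Alternative 1:** The C2–O and C3–O bonds are traced back to an oxirane and from there to the prochiral dienol A1, whose two alkenes are enantiotopic.
- Forward key step: VO(OiPr)3 with a chiral bishydroxamic acid ligand and tert-butyl hydroperoxide epoxidises one alkene syn to the C1 hydroxyl and gives the syn-epoxy alcohol A2.
- For it: it is catalytic and asymmetric, the C7 benzoate is already in place, and C1 and C2 are set in one step from achiral material. On step count to the first chiral intermediate it is stronger than the sugar route.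
- Against it: the absolute configuration depends entirely on enantiotopic-group selection by the catalyst at a tertiary carbinol. A1 is a doubly allylic tertiary alcohol that can ionise and aromatise under a Lewis-acidic metal. A2 still lacks the C6 carbonyl group, has its alkene at C5=C6 and a methylene at C4. The end game therefore still needs a regioselective trans-opening of the oxirane at C3 by benzoate, an allylic oxidation with transposition of the alkene, and differentiation of the C2 hydroxyl.
- Comparison: the chosen route is longer at the front but takes C2 and C3 from the sugar with certainty and delivers the enone oxidation pattern directly in the key step.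

**Alternative 2:** The C4=C5 double bond is cut, which leads to the acyclic dienone A3, carrying a vinyl ketone at C6 and a vinyl group at C3.
- Forward key step: the second-generation Grubbs catalyst closes A3 to the cyclohexenone A4, which carries both benzoates and a cis-fused acetonide on the C1 and C2 oxygens.
- For it: ring-closing metathesis is dependable, and the end game is only acetonide removal and acetylation. On the placing of the acyl groups this is stronger than the chosen route, which needs a selective benzoylation.
- Against it: the quaternary C1 with its oxygenated branch must be built on an open chain derived from a hexose, which costs a branching reaction and several protecting-group changes. The vinyl ketone next to a quaternary centre is an electron-poor, hindered metathesis partner and is prone to conjugate addition. The step count to A3 alone is expected to exceed the whole sequence to 15.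
- Comparison: the chosen route creates the quaternary centre in the ring-forming step itself and needs no branched sugar.

**Alternative 3:** The C3–C4 bond is cut, which leads to the (Z)-iodoenone aldehyde A5.
- Forward key step: CrCl2 with catalytic NiCl2 turns the vinyl iodide into a vinylchromium species that adds to the C3 aldehyde and gives the hydroxy enone A6.
- For it: the conditions are mild and select the aldehyde over the ketone. C3–OH emerges as the only free hydroxyl, so its benzoylation is unambiguous, again a point on which it is stronger than the chosen route.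
- Against it: the C3 configuration is created in the ring closure and must come out trans to C2–O by substrate control alone. A5 combines a (Z)-β-iodo enone, which can isomerise and undergo addition–elimination, with an α-alkoxy aldehyde whose C2 can epimerise. CrCl2 is needed in large excess, and the quaternary C1 again has to be made beforehand.
- Comparison: the chosen route brings in C2 and C3 intact and forms only C1, stereospecifically, in the key step.

Key step: step 11

Assumption: furanosides 2–4 are carried as anomeric mixtures and 7 and 8 as carbinol epimers, because these carbons become the aldehyde carbon of 5 and the ketone carbon of 9.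

## Route

Step 1
Reactants: 1 D-arabinose
Product: 2 methyl D-arabinofuranoside (anomeric mixture)
Conditions: HCl (cat.), MeOH, rt; neutralise (NaHCO3) before concentration
Reagents that add atoms: methanol, CO
Why: Kinetic Fischer glycosidation: in dilute methanolic acid at room temperature the furanosides form faster than the pyranosides, and neutralisation before concentration freezes this mixture. Both anomers serve.

Step 2
Reactants: 2 methyl D-arabinofuranoside
Product: 3 methyl 5-deoxy-5-iodo-D-arabinofuranoside (anomeric mixture)
Conditions: PPh3, I2, imidazole, THF, 50 °C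
Reagents that add atoms: iodine, II
Why: Appel-type iodination under Garegg–Samuelsson conditions: the bulky oxyphosphonium group forms at the primary C-5 hydroxyl and is displaced there by iodide, while the two secondary hydroxyls of the trans-diol stay free.

Step 3
Reactants: 3 methyl 5-deoxy-5-iodo-D-arabinofuranoside
Product: 4 methyl 2,3-bis-O-(tert-butyldimethylsilyl)-5-deoxy-5-iodo-D-arabinofuranoside (anomeric mixture)
Conditions: TBSOTf, 2,6-lutidine, CH2Cl2, 0 °C → rt
Reagents that add atoms: tert-butyldimethylsilyl trifluoromethanesulfonate, CC(C)(C)[Si](C)(C)OS(=O)(=O)C(F)(F)F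
Why: Silylation with the silyl triflate and a hindered pyridine base converts both hydroxyls of the trans-diol into silyl ethers; the primary iodide and the methyl acetal are inert under these buffered, non-nucleophilic conditions.

Step 4
Reactants: 4 methyl 2,3-bis-O-(tert-butyldimethylsilyl)-5-deoxy-5-iodo-D-arabinofuranoside
Product: 5 (2S,3R)-2,3-bis(tert-butyldimethylsilyloxy)pent-4-enal
Conditions: Zn dust (activated), THF/H2O 4:1, ultrasound, 40 °C
Reagents that add atoms: none
Why: Bernet–Vasella reductive fragmentation: zinc inserts into the C–I bond and the organozinc expels the ring oxygen, which gives the terminal alkene and frees the anomeric carbon as the aldehyde with loss of methanol. The sugar carbons C-2 and C-3 are not involved, so their configuration passes unchanged into 5, which is used crude to avoid epimerisation next to the aldehyde.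

Step 5
Reactants: 5 (2S,3R)-2,3-bis(tert-butyldimethylsilyloxy)pent-4-enal; 6 vinylmagnesium bromide
Product: 7 (4R,5R)-4,5-bis(tert-butyldimethylsilyloxy)hepta-1,6-dien-3-ol (both C3 epimers)
Conditions: THF, −78 → −20 °C; H2O quench
Reagents that add atoms: none
Why: Grignard addition to the aldehyde; the configuration of the new carbinol is of no consequence because it is oxidised in step 7. Low temperature keeps the magnesium alkoxide from taking over a neighbouring silyl group.

Step 6
Reactants: 7 (4R,5R)-4,5-bis(tert-butyldimethylsilyloxy)hepta-1,6-dien-3-ol
Product: 8 (4R,5R)-4,5-bis(tert-butyldimethylsilyloxy)cyclopent-2-en-1-ol (both C1 epimers)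
Conditions: second-generation Grubbs catalyst (3 mol %), CH2Cl2, 40 °C
Reagents that add atoms: none
Why: Ring-closing metathesis of the two terminal alkenes with loss of ethylene closes the cyclopentene; the ruthenium carbene tolerates the free allylic hydroxyl and the silyl ethers, and five-membered ring closure from a 1,6-diene is fast.

Step 7
Reactants: 8 (4R,5R)-4,5-bis(tert-butyldimethylsilyloxy)cyclopent-2-en-1-ol
Product: 9 (4R,5S)-4,5-bis(tert-butyldimethylsilyloxy)cyclopent-2-en-1-one
Conditions: Dess–Martin periodinane, pyridine, CH2Cl2, 0 °C → rt
Reagents that add atoms: none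
Why: Dess–Martin oxidation of the allylic alcohol to the enone under buffered, non-basic conditions, so that the stereocentre next to the new carbonyl group (C2 of the target) does not epimerise and no silyloxy group is eliminated.

Step 8
Reactants: 9 (4R,5S)-4,5-bis(tert-butyldimethylsilyloxy)cyclopent-2-en-1-one; 10 ethyl vinyl ether
Product: 12 (1R,4R,5S)-4,5-bis(tert-butyldimethylsilyloxy)-1-(1-ethoxyethenyl)cyclopent-2-en-1-ol, via 1-ethoxyvinyllithium 11 (not isolated)
Conditions: 10 (excess), t-BuLi, THF, −78 → 0 °C; then 9, −78 °C; aq. NaHCO3 quench
Reagents that add atoms: none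
Why: Deprotonation of ethyl vinyl ether at its α-carbon gives an acyl anion equivalent with no leaving group next to the carbanion, and this hard organolithium adds to the carbonyl carbon of the enone (1,2-addition). It approaches the carbonyl face opposite to the adjacent C2 silyloxy group (steric and Felkin–Anh control), which sets C6 with the hydroxyl cis and the two-carbon unit trans to C2–O.

Step 9
Reactants: 12 (1R,4R,5S)-4,5-bis(tert-butyldimethylsilyloxy)-1-(1-ethoxyethenyl)cyclopent-2-en-1-ol
Product: 14 1-[(1R,4R,5S)-4,5-bis(tert-butyldimethylsilyloxy)-1-hydroxycyclopent-2-en-1-yl]-2-hydroxyethan-1-one, via ethyl hemiketal 13 (not isolated)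
Conditions: OsO4 (2 mol %), N-methylmorpholine N-oxide (1.1 equiv), acetone/H2O, 0 °C
Reagents that add atoms: osmium tetroxide, O=[Os](=O)(=O)=O; N-methylmorpholine N-oxide, C[N+]1([O-])CCOCC1
Why: Upjohn dihydroxylation: OsO4 attacks the electron-rich enol ether alkene much faster than the hindered, oxygen-flanked ring alkene. The hemiketal 13 then loses ethanol, so C7 receives its hydroxyl and C1 its carbonyl oxygen in one operation; no stereocentre is formed or touched.

Step 10
Reactants: 14 1-[(1R,4R,5S)-4,5-bis(tert-butyldimethylsilyloxy)-1-hydroxycyclopent-2-en-1-yl]-2-hydroxyethan-1-one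
Product: 15 1-[(1R,4R,5S)-4,5-bis(tert-butyldimethylsilyloxy)-1-hydroxycyclopent-2-en-1-yl]-2-(tert-butyldimethylsilyloxy)ethan-1-one
Conditions: TBSCl (1.1 equiv), imidazole, CH2Cl2, 0 °C
Reagents that add atoms: tert-butyldimethylsilyl chloride, CC(C)(C)[Si](C)(C)Cl
Why: Silylation of the primary hydroxyl with the silyl chloride and imidazole; the tertiary C6 hydroxyl is too hindered to react and stays free, as the key step requires.

Step 11
Reactants: 15 1-[(1R,4R,5S)-4,5-bis(tert-butyldimethylsilyloxy)-1-hydroxycyclopent-2-en-1-yl]-2-(tert-butyldimethylsilyloxy)ethan-1-one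
Product: 16 (4R,5S,6S)-4,5-bis(tert-butyldimethylsilyloxy)-6-[(tert-butyldimethylsilyloxy)methyl]-6-hydroxycyclohex-2-en-1-one
Conditions: Al(OtBu)3 (1.5 equiv), toluene, rt → 70 °C; aq. potassium sodium tartrate work-up
Reagents that add atoms: none
Why: Ligand exchange puts the C6 hydroxyl of 15 on aluminium, which also binds the C1 carbonyl oxygen, so that a five-membered chelate holds the two C–O bonds syn-periplanar and polarises the carbonyl group. In this geometry the C6–C2 σ-bond lies parallel to the π* orbital at C1 and shifts suprafacially to C1 while the C6–O bond becomes the new carbonyl group; C2 keeps its configuration. The closest known reaction type is the Lewis-acid-promoted α-ketol (acyloin) rearrangement with ring enlargement of 1-acylcycloalkanols, as in the D-homoannulation of 17-hydroxy-20-keto steroids. The six-membered ring is not closed by a cyclisation but arises by ring enlargement through this 1,2-shift, so no exo or endo mode applies. The new stereocentre C1 is controlled by two elements of 15: the chelate fixes which face of the C1 carbonyl group is turned towards C2, and the acyl group stands trans to the C2 oxygen, so that the oxygen that becomes the C1 hydroxyl ends cis to C2–O and C7 trans to it, which is the (S) configuration at C1. The step needs migration of C2 and not of the vinylic C5; the shift is reversible, and only migration of C2 gives the conjugated enone and relieves the cyclopentene strain, so this product is the thermodynamic sink. Al(OtBu)3 has no hydrogen on its carbinol carbons and cannot reduce a ketone by hydride transfer, and the three silyl ethers are poor ligands that do not compete for the metal.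

Step 12
Reactants: 16 (4R,5S,6S)-4,5-bis(tert-butyldimethylsilyloxy)-6-[(tert-butyldimethylsilyloxy)methyl]-6-hydroxycyclohex-2-en-1-one
Product: 17 (4R,5S,6S)-4,5,6-trihydroxy-6-(hydroxymethyl)cyclohex-2-en-1-one
Conditions: HF·pyridine, pyridine, THF, 0 °C → rt
Reagents that add atoms: none
Why: Fluoride-mediated cleavage of all three silyl ethers under buffered acidic conditions; basic fluoride sources are avoided because the γ-oxygenated enone and the β-hydroxy ketone would suffer elimination or retro-aldol cleavage. The polar tetraol is isolated without aqueous extraction, by evaporation and filtration through silica.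

Step 13
Reactants: 17 (4R,5S,6S)-4,5,6-trihydroxy-6-(hydroxymethyl)cyclohex-2-en-1-one; 18 benzoyl chloride
Product: 19 zeylenone, [(1S,5R,6S)-5-(benzoyloxy)-1,6-dihydroxy-2-oxocyclohex-3-en-1-yl]methyl benzoate
Conditions: 18 (2.1 equiv), pyridine, CH2Cl2, −40 → −10 °C
Reagents that add atoms: none
Why: Acylation with two equivalents of the acid chloride at low temperature follows accessibility: the primary C7 hydroxyl reacts first, then the allylic C3 hydroxyl, which has an sp2 carbon as one neighbour. The C2 hydroxyl, wedged between the quaternary C1 and C3, is slower, and the tertiary C1 hydroxyl does not react.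

Step 14
Reactants: 19 zeylenone; 20 acetic anhydride
Product: 21 2-O-acetylzeylenone, [(1S,5R,6S)-6-(acetyloxy)-5-(benzoyloxy)-1-hydroxy-2-oxocyclohex-3-en-1-yl]methyl benzoate
Conditions: 20 (1.5 equiv), pyridine, 4-(dimethylamino)pyridine (cat.), CH2Cl2, 0 °C
Reagents that add atoms: none
Why: Acetylation of the one remaining secondary hydroxyl; the tertiary C1 hydroxyl is not acylated under these mild conditions, and low temperature with a weak base avoids acyl migration and elimination.

## Compound list

1 | D-arabinose | O=C[C@@H](O)[C@H](O)[C@H](O)CO | starting material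
2 | methyl D-arabinofuranoside (anomeric mixture) | COC1O[C@H](CO)[C@@H](O)[C@@H]1O | intermediate
3 | methyl 5-deoxy-5-iodo-D-arabinofuranoside (anomeric mixture) | COC1O[C@H](CI)[C@@H](O)[C@@H]1O | intermediate
4 | methyl 2,3-bis-O-(tert-butyldimethylsilyl)-5-deoxy-5-iodo-D-arabinofuranoside (anomeric mixture) | COC1O[C@H](CI)[C@@H](O[Si](C)(C)C(C)(C)C)[C@@H]1O[Si](C)(C)C(C)(C)C | intermediate
5 | (2S,3R)-2,3-bis(tert-butyldimethylsilyloxy)pent-4-enal | O=C[C@@H](O[Si](C)(C)C(C)(C)C)[C@H](O[Si](C)(C)C(C)(C)C)C=C | intermediate
6 | vinylmagnesium bromide | C=C[Mg]Br | starting material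
7 | (4R,5R)-4,5-bis(tert-butyldimethylsilyloxy)hepta-1,6-dien-3-ol (both C3 epimers) | C=CC(O)[C@@H](O[Si](C)(C)C(C)(C)C)[C@H](O[Si](C)(C)C(C)(C)C)C=C | intermediate
8 | (4R,5R)-4,5-bis(tert-butyldimethylsilyloxy)cyclopent-2-en-1-ol (both C1 epimers) | OC1C=C[C@@H](O[Si](C)(C)C(C)(C)C)[C@@H]1O[Si](C)(C)C(C)(C)C | intermediate
9 | (4R,5S)-4,5-bis(tert-butyldimethylsilyloxy)cyclopent-2-en-1-one | O=C1C=C[C@@H](O[Si](C)(C)C(C)(C)C)[C@@H]1O[Si](C)(C)C(C)(C)C | intermediate
10 | ethyl vinyl ether | C=COCC | starting material
11 | 1-ethoxyvinyllithium | [Li]C(=C)OCC | intermediate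
12 | (1R,4R,5S)-4,5-bis(tert-butyldimethylsilyloxy)-1-(1-ethoxyethenyl)cyclopent-2-en-1-ol | C=C(OCC)[C@@]1(O)C=C[C@@H](O[Si](C)(C)C(C)(C)C)[C@@H]1O[Si](C)(C)C(C)(C)C | intermediate
13 | 1-[(1R,4R,5S)-4,5-bis(tert-butyldimethylsilyloxy)-1-hydroxycyclopent-2-en-1-yl]-1-ethoxyethane-1,2-diol (ethyl hemiketal, either configuration at the ketal carbon) | OCC(O)(OCC)[C@@]1(O)C=C[C@@H](O[Si](C)(C)C(C)(C)C)[C@@H]1O[Si](C)(C)C(C)(C)C | intermediate
14 | 1-[(1R,4R,5S)-4,5-bis(tert-butyldimethylsilyloxy)-1-hydroxycyclopent-2-en-1-yl]-2-hydroxyethan-1-one | O=C(CO)[C@@]1(O)C=C[C@@H](O[Si](C)(C)C(C)(C)C)[C@@H]1O[Si](C)(C)C(C)(C)C | intermediate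
15 | 1-[(1R,4R,5S)-4,5-bis(tert-butyldimethylsilyloxy)-1-hydroxycyclopent-2-en-1-yl]-2-(tert-butyldimethylsilyloxy)ethan-1-one | O=C(CO[Si](C)(C)C(C)(C)C)[C@@]1(O)C=C[C@@H](O[Si](C)(C)C(C)(C)C)[C@@H]1O[Si](C)(C)C(C)(C)C | intermediate
16 | (4R,5S,6S)-4,5-bis(tert-butyldimethylsilyloxy)-6-[(tert-butyldimethylsilyloxy)methyl]-6-hydroxycyclohex-2-en-1-one | CC(C)(C)[Si](C)(C)OC[C@]1(O)[C@@H](O[Si](C)(C)C(C)(C)C)[C@H](O[Si](C)(C)C(C)(C)C)C=CC1=O | intermediate
17 | (4R,5S,6S)-4,5,6-trihydroxy-6-(hydroxymethyl)cyclohex-2-en-1-one | OC[C@]1(O)[C@@H](O)[C@H](O)C=CC1=O | intermediate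
18 | benzoyl chloride | O=C(Cl)c1ccccc1 | starting material
19 | zeylenone, [(1S,5R,6S)-5-(benzoyloxy)-1,6-dihydroxy-2-oxocyclohex-3-en-1-yl]methyl benzoate | O[C@H]1[C@H](OC(=O)c2ccccc2)C=CC(=O)[C@]1(O)COC(=O)c1ccccc1 | intermediate
20 | acetic anhydride | CC(=O)OC(C)=O | starting material
21 | 2-O-acetylzeylenone, [(1S,5R,6S)-6-(acetyloxy)-5-(benzoyloxy)-1-hydroxy-2-oxocyclohex-3-en-1-yl]methyl benzoate | CC(=O)O[C@H]1[C@H](OC(=O)c2ccccc2)C=CC(=O)[C@]1(O)COC(=O)c1ccccc1 | target

## Step count and least certain steps

Total step count: 14. Longest linear sequence: 14 steps (1 → 21); the route is fully linear.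

**Step 11 (key step).**
- Risk: a non-chelated pathway may compete, in which the C1 carbonyl oxygen points away from the C6 oxygen, and erode the configuration at C1. The reaction may also stall at temperatures the substrate tolerates. On prolonged heating a silyl group may shift to a neighbouring aluminium alkoxide, or a silyloxy group may be lost from the γ-position of the enone.
- Fallback: the shift is moved to the aldehyde oxidation level, where the driving force is larger and C1 is not set by the shift. It sets out from 9 and returns at 17.
  - 2-Lithio-1,3-dithiane (from 1,3-dithiane and n-BuLi) would add to 9 anti to the C2 oxygen to give the dithianyl carbinol F1.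
  - MeI and CaCO3 in aqueous MeCN would free the α-hydroxy aldehyde F2.
  - Mild Lewis acid or gentle warming would shift C2 onto the formyl carbon and give the ring-expanded 6-hydroxycyclohexenone F3, in which C1 still carries hydrogen.
  - Et3SiCl and imidazole would give the triethylsilyl ether F4.
  - Kinetic enolisation at C1 with lithium diisopropylamide at −78 °C and aldol addition to monomeric formaldehyde, anti to the C2 silyloxy group, would give the hydroxymethyl ketone F5 with C7 trans to C2–O.
  - HF·pyridine would convert F5 into tetraol 17.

**Step 8.**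
- Risk: the strongly basic vinyllithium may deprotonate the carbon between the carbonyl group and the silyloxy-bearing carbon, followed by loss of that silyloxy group. Facial selectivity may be incomplete because the more distant C3 silyloxy group lies on the face of attack. The acid-labile enol ether may hydrolyse on work-up.
- Fallback: a less basic nucleophile and a more robust adduct, from 9 back to 15.
  - Vinylmagnesium bromide 6 (with anhydrous CeCl3 if needed) would give the vinyl carbinol F6.
  - OsO4 with N-methylmorpholine N-oxide would dihydroxylate the accessible monosubstituted alkene to the side-chain diol F7.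
  - TBSCl and imidazole would give the primary silyl ether F8.
  - Oxidation of the secondary hydroxyl with SO3·pyridine, dimethyl sulfoxide and iPr2NEt would give 15.
  - Epimers at C6, if formed, would be separated at the stage of F6.

**Step 9.**
- Risk: the enol ether may hydrolyse to the methyl ketone before it is oxidised, or the ring alkene may be over-oxidised if the difference in rate is smaller than expected.
- Fallback: the hydrolysis is accepted and the oxygen is put on C7 by enol silane oxidation, from 12 back to 14.
  - Dilute oxalic acid in wet THF would give the methyl ketone F9.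
  - Me3SiOTf and Et3N would silylate the tertiary hydroxyl and form the only possible enol silane, F10.
  - Rubottom oxidation with m-chloroperbenzoic acid, which attacks the silyl enol ether far faster than the ring alkene, would give the silyloxy ketone F11.
  - Citric acid in methanol would remove both trimethylsilyl groups to give 14.

**Step 13.**
- Risk: once C7 is acylated, the C2 hydroxyl may compete with the C3 hydroxyl, or a benzoyl group may wander from O3 to O2. Over-acylation to a tribenzoate is also possible.
- Fallback: the cis relation of the C1 and C2 oxygens is used to block C2, from 17 back to 19.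
  - One equivalent of benzoyl chloride 18 at −40 °C would give the primary monobenzoate F12.
  - 2,2-Dimethoxypropane with pyridinium p-toluenesulfonate would tie the cis C1/C2 diol into the acetonide F13; the trans C2/C3 diol cannot form a five-membered acetal without strain.
  - Benzoyl chloride and pyridine would acylate the only free hydroxyl, at C3, to give the acetonide dibenzoate F14.
  - Aqueous CF3CO2H would remove the acetonide to give 19.

## Further compounds

F1 | step 11 | 1-(1,3-dithian-2-yl)-4,5-trans-bis(tert-butyldimethylsilyloxy)cyclopent-2-en-1-ol, hydroxyl cis to the adjacent silyloxy group | C1(SCCCS1)[C@@]2(O)C=C[C@@H](O[Si](C)(C)C(C)(C)C)[C@@H]2O[Si](C)(C)C(C)(C)C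
F2 | step 11 | 1-hydroxy-4,5-trans-bis(tert-butyldimethylsilyloxy)cyclopent-2-ene-1-carbaldehyde, hydroxyl cis to the adjacent silyloxy group | O=C[C@@]1(O)C=C[C@@H](O[Si](C)(C)C(C)(C)C)[C@@H]1O[Si](C)(C)C(C)(C)C
F3 | step 11 | 6-hydroxy-4,5-trans-bis(tert-butyldimethylsilyloxy)cyclohex-2-en-1-one (C2 and C3 as in 16, either configuration at the carbinol carbon) | OC1[C@@H](O[Si](C)(C)C(C)(C)C)[C@H](O[Si](C)(C)C(C)(C)C)C=CC1=O
F4 | step 11 | 4,5-trans-bis(tert-butyldimethylsilyloxy)-6-(triethylsilyloxy)cyclohex-2-en-1-one | CC[Si](CC)(CC)OC1[C@@H](O[Si](C)(C)C(C)(C)C)[C@H](O[Si](C)(C)C(C)(C)C)C=CC1=O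
F5 | step 11 | 4,5-bis(tert-butyldimethylsilyloxy)-6-(hydroxymethyl)-6-(triethylsilyloxy)cyclohex-2-en-1-one, configuration as in 16 | OC[C@]1(O[Si](CC)(CC)CC)[C@@H](O[Si](C)(C)C(C)(C)C)[C@H](O[Si](C)(C)C(C)(C)C)C=CC1=O
F6 | step 8 | 1-ethenyl-4,5-trans-bis(tert-butyldimethylsilyloxy)cyclopent-2-en-1-ol, hydroxyl cis to the adjacent silyloxy group | C=C[C@@]1(O)C=C[C@@H](O[Si](C)(C)C(C)(C)C)[C@@H]1O[Si](C)(C)C(C)(C)C
F7 | step 8 | 1-[4,5-bis(tert-butyldimethylsilyloxy)-1-hydroxycyclopent-2-en-1-yl]ethane-1,2-diol (side-chain carbinol epimers) | OCC(O)[C@@]1(O)C=C[C@@H](O[Si](C)(C)C(C)(C)C)[C@@H]1O[Si](C)(C)C(C)(C)C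
F8 | step 8 | 1-[4,5-bis(tert-butyldimethylsilyloxy)-1-hydroxycyclopent-2-en-1-yl]-2-(tert-butyldimethylsilyloxy)ethan-1-ol (side-chain carbinol epimers) | CC(C)(C)[Si](C)(C)OCC(O)[C@@]1(O)C=C[C@@H](O[Si](C)(C)C(C)(C)C)[C@@H]1O[Si](C)(C)C(C)(C)C
F9 | step 9 | 1-[4,5-bis(tert-butyldimethylsilyloxy)-1-hydroxycyclopent-2-en-1-yl]ethan-1-one, configuration as in 14 | CC(=O)[C@@]1(O)C=C[C@@H](O[Si](C)(C)C(C)(C)C)[C@@H]1O[Si](C)(C)C(C)(C)C
F10 | step 9 | 4,5-bis(tert-butyldimethylsilyloxy)-1-(trimethylsilyloxy)-1-[1-(trimethylsilyloxy)ethenyl]cyclopent-2-ene, configuration as in 14 | C=C(O[Si](C)(C)C)[C@@]1(O[Si](C)(C)C)C=C[C@@H](O[Si](C)(C)C(C)(C)C)[C@@H]1O[Si](C)(C)C(C)(C)C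
F11 | step 9 | 1-[4,5-bis(tert-butyldimethylsilyloxy)-1-(trimethylsilyloxy)cyclopent-2-en-1-yl]-2-(trimethylsilyloxy)ethan-1-one, configuration as in 14 | C[Si](C)(C)OCC(=O)[C@@]1(O[Si](C)(C)C)C=C[C@@H](O[Si](C)(C)C(C)(C)C)[C@@H]1O[Si](C)(C)C(C)(C)C
F12 | step 13 | 7-O-benzoyl tetraol, [(1S,5R,6S)-1,5,6-trihydroxy-2-oxocyclohex-3-en-1-yl]methyl benzoate | O=C(OC[C@]1(O)[C@@H](O)[C@H](O)C=CC1=O)c1ccccc1
F13 | step 13 | 7-O-benzoyl-1,2-O-isopropylidene tetraol (cis-fused acetonide on the C1 and C2 oxygens, C3 hydroxyl free) | O=C(c1ccccc1)OC[C@]12OC(C)(C)O[C@H]1[C@H](O)C=CC2=O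
F14 | step 13 | 1,2-O-isopropylidenezeylenone (cis-fused acetonide of the 3,7-dibenzoate) | O=C(c1ccccc1)OC[C@]12OC(C)(C)O[C@H]1[C@H](OC(=O)c1ccccc1)C=CC2=O
A1 | alternative 1 | (1-hydroxycyclohexa-2,5-dien-1-yl)methyl benzoate (prochiral dienol) | O=C(OCC1(O)C=CCC=C1)c1ccccc1
A2 | alternative 1 | (2-hydroxy-7-oxabicyclo[4.1.0]hept-3-en-2-yl)methyl benzoate, oxirane on C2 and C3 cis to the C1 hydroxyl | O=C(c1ccccc1)OC[C@]1(O)[C@H]2O[C@H]2CC=C1
A3 | alternative 2 | [5-[1-(benzoyloxy)prop-2-en-1-yl]-2,2-dimethyl-4-(prop-2-enoyl)-1,3-dioxolan-4-yl]methyl benzoate (acyclic dienone, configuration as in the SMILES) | C=CC(=O)[C@@]1(COC(=O)c2ccccc2)OC(C)(C)O[C@H]1[C@H](OC(=O)c1ccccc1)C=C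
A4 | alternative 2 | 1,2-O-isopropylidenezeylenone (cyclohexenone dibenzoate with cis-fused acetonide on the C1 and C2 oxygens) | O=C(c1ccccc1)OC[C@]12OC(C)(C)O[C@H]1[C@H](OC(=O)c1ccccc1)C=CC2=O
A5 | alternative 3 | 5-[(tert-butyldimethylsilyloxy)methyl]-5-[(2Z)-3-iodoprop-2-enoyl]-2,2-dimethyl-1,3-dioxolane-4-carbaldehyde (configuration as in the SMILES) | O=C[C@@H]1OC(C)(C)O[C@]1(CO[Si](C)(C)C(C)(C)C)C(=O)/C=C\I
A6 | alternative 3 | 7-O-(tert-butyldimethylsilyl)-1,2-O-isopropylidene tetraol (4-hydroxycyclohex-2-enone with cis-fused acetonide, C3 hydroxyl trans to the C2 oxygen) | CC(C)(C)[Si](C)(C)OC[C@]12OC(C)(C)O[C@H]1[C@H](O)C=CC2=O
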